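In the delta run left-handed product stood at 3.9% after 50.0 min, in the zeta run at 2.5% after 60.0 min, and two colleagues read these runs differently.

common to all: left-handed substrate 0.50 M; right-handed substrate 0.50 M
- zeta: reagent 0.083 M; free catalyst 5 mM; run made earlier
- delta: reagent 0.19 M; free catalyst 5 mM; run made earlier
- Wednesday's: reagent 0.120 M; free catalyst 5.0 mM; time 2.0 h
- Tuesday's: reagent 0.200 M; free catalyst 5.0 mM; time 2.0 h
- Friday's: reagent 0.300 M; free catalyst 5.0 mM; time 2.0 h

| run | time / min | left-handed product / % | right-handed product / % |
|---|---|---|---|
| zeta | 30.0 | 0.5 | 0.1 |
| zeta | 60.0 | 2.5 | 0.1 |
| zeta | 90.0 | 3.4 | 0.5 |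
| zeta | 120 | 3.5 | 0.2 |
| delta | 10.0 | 1.0 | 0.2 |
| delta | 20.0 | 0.7 | 0 |
| delta | 50.0 | 3.9 | 0.6 |
| delta | 120 | 7.7 | 0.4 |

(standard deviation of a reading: 0.5 percentage points)

- free catalyst is single-handed; left-handed substrate and right-handed substrate are mirror images of each other, charged as a racemate, each of them at the stated concentration
- an excess is the difference of the two amounts in percent of their sum
- "hardly changes" means that all values lie within two and a half points (for a concentration: within two and a half percent of the largest)

* excess of left-handed product over right-handed product at the end for Wednesday's, Tuesday's, Friday's, in this order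
* how that number moves from the first to the last of them (falls all the way / hardly changes / falls, then rises / rises all the way / rises, then falls)

The first colleague looks at the last reading of each run. Product per reagent charged is 0.446 in zeta and 0.426 in delta, so he says product follows reagent, and the selectivity factor, left-handed over right-handed product, stays with the catalyst.

The second colleague, whose reckoning I commit to, looks at average speed up to the two readings above. From zeta to delta the reagent charge rises 2.29 times, but left-handed product per minute rises 1.87 times, which is less. She defines the reagent order of left-handed product, the logarithm of the rise in its speed divided by the logarithm of the rise in reagent, 0.757. This is a weak reading, with a scatter of 0.5 percentage points on 2.5%. Right-handed product is too small to give an order, 0.4% at the end of delta being less than the scatter, so she assumes order one for it.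

Summing the readings of both runs gives a selectivity factor of 11.0, a loose level, which she assigns to Wednesday's, whose reagent charge lies between those of the runs. The factor then goes with reagent to the power of the order less one, so her excesses are 83.4%, 81.4% and 79.7%. That is a fall of 3.7 points, against the 2.5 points that "hardly changes" allows.

His number is the forecast, 85%, 84%, 83%, hardly changes: “the excess should hardly change”.

The flask gives 74.9%, 71.3% and 67.0%, so the excess falls all the way, by 7.9 points against her 3.7 points, and from a lower level than hers. His constancy has its region along the clock inside one flask: Friday's shows 66.2% at 1.00 h and 67.0% at 2.00 h.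

    free catalyst + left-handed substrate ⇌ catalyst intermediate A (K = 9.40 L mol⁻¹, k = 860 L mol⁻¹ h⁻¹)
    free catalyst + right-handed substrate ⇌ catalyst intermediate B (K = 20.0 L mol⁻¹, k = 1800 L mol⁻¹ h⁻¹)
    reagent + catalyst intermediate A → free catalyst + left-handed product (k = 330 L mol⁻¹ h⁻¹)
    reagent + catalyst intermediate B → free catalyst + right-handed product (k = 17.0 L mol⁻¹ h⁻¹)
    reagent ⇌ dormant form (K = 2.70, k = 0.180 h⁻¹)

At 1.00 h left-handed product stands at 3.55% in Wednesday's, and her order 0.757 carried from there gives 5.22% for Tuesday's, which holds 5.32%, and 7.10% for Friday's, which holds 7.10%. At the asked time the left-handed step runs 7.42 times faster than the right-handed step in Wednesday's, with catalyst intermediate A at 25.7% and catalyst intermediate B, the resting state, at 67.3%, but 5.52 times faster in Friday's, with 20.4% and 71.8%.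

(All runs are simulated with made-up constants; noise was put on by code.)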